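**Strategy.** The chalcone is cut at its Cα=Cβ double bond (Claisen–Schmidt) into an (R)-dihydrobenzofuranyl methyl ketone and 2,2-dimethylchroman-6-carbaldehyde. Everything rests on the chroman. Besides the fused pyran ring, ring B bears only one substituent, at C6, para to the O1-bearing C8a. O1–C8a≡C8 is therefore read as an ynol ether, C4a≡C5 as an alkyl alkyne and C6≡C7 as a propiolate. One Rh(I)-catalysed [2+2+2] cycloaddition forms C4a–C8a, C5–C6 and C7–C8 and closes benzene ring B and the dihydropyran ring together. Its precursor is the oxygen-tethered 1,7-diyne HC≡C–O–CMe2–CH2CH2–C≡CH. The single stereocentre comes from an enantioselective Pd-catalysed isoprene heteroannulation.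

Key step: step 3

Assumption: chroman numbering is O1, C2(Me2), C3, C4, C4a, C5–C8, C8a. The ligand antipode in step 6 is taken to be the one that gives the (2R) product, by analogy with the 6-deoxy 5-acetyl-2-isopropenyl-2,3-dihydrobenzofuran case; the antipodal ligand is used if the sense proves opposite.

Step 1
Reactants: 1 methyl pent-4-ynoate
Product: 2 2-methylhex-5-yn-2-ol
Conditions: MeMgBr (3.3 equiv), THF, 0 °C → rt; sat. aq NH4Cl
Reagents that add atoms: methylmagnesium bromide, C[Mg]Br
Why: Double Grignard addition to the ester carbonyl delivers the gem-dimethyl carbinol, the third equivalent being consumed by the acidic alkyne C–H, which is restored on work-up.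

Step 2
Reactants: 2 2-methylhex-5-yn-2-ol; 3 trichloroethylene
Product: 6 5-(ethynyloxy)-5-methylhex-1-yne, via dichlorovinyl ether 4 (not isolated), via dilithio diyne 5 (not isolated)
Conditions: KH (1.1 equiv), THF, 0 °C → rt; 3 (1.05 equiv), −50 °C → rt; n-BuLi (3.3 equiv), −78 → −40 °C; H2O, −78 °C; pentane extraction, basic alumina plug, concentrated at ≤ 0 °C, stored cold in solution and used the same day
Reagents that add atoms: none
Why: This is the standard one-pot alcohol-to-alkynyl-ether sequence, in which the potassium alkoxide adds to dichloroacetylene released from 3 (net vinylic substitution) to give 4, and n-BuLi then dehydrochlorinates 4 and exchanges the remaining chlorine for lithium, one further equivalent covering the alkyne C–H, so that a cold, non-acidic quench of 5 gives 6, which is never warmed because of its retro-ene lability.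

Step 3
Reactants: 6 5-(ethynyloxy)-5-methylhex-1-yne; 7 methyl propiolate
Product: 8 methyl 2,2-dimethylchroman-6-carboxylate
Conditions: [Rh(cod)2]BF4 (5 mol %), rac-BINAP (5 mol %), H2 pre-activation; 7 (2 equiv), CH2Cl2 (dilute), 4 Å MS, 0 → 20 °C; 6 added by syringe pump over 6 h
Reagents that add atoms: none
Why: Proposed new method: the closest known reaction types are the room-temperature cationic Rh(I)/bisphosphine [2+2+2] cycloadditions of tethered diynes with propiolates and of aryl ethynyl ethers as free monoynes, together with the ynamide-tethered diyne variant, whereas a diyne whose tether begins at the oxygen of a tert-alkyl ethynyl ether has not been used. Oxidative coupling of both alkynes of 6 on Rh(I) joins the two substituted alkyne carbons (C8a–C4a) and so closes the dihydropyran ring by cyclometallation across the four-atom O1–C2–C3–C4 tether, which the gem-dimethyl group at C2 pre-folds, giving a bicyclic rhodacyclopentadiene with Rh on C8 and C5. Insertion of 7 and C–C reductive elimination from the seven-membered rhodacycle then form C7–C8 and C5–C6 and close benzene ring B. The step needs the ester on C6 rather than C7: C8 is the β-carbon of an enol ether and the more nucleophilic Rh–C terminus, so it bonds to the electrophilic CH end of 7 and leaves the ester-bearing carbon for C5, and the alternative order of events (donor and acceptor alkyne coupling first through their CH termini, pendant alkyne inserting last) ends in the same isomer. It also needs cross- rather than self-trimerisation and survival of the ynol ether, which slow addition of 6 to a modest excess of 7, a dry acid-free medium and a temperature at or below 20 °C (below the onset of retro-ene fragmentation) should secure. No stereocentre is created.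

Step 4
Reactants: 8 methyl 2,2-dimethylchroman-6-carboxylate
Product: 9 (2,2-dimethylchroman-6-yl)methanol
Conditions: LiAlH4, THF, 0 °C; H2O work-up
Reagents that add atoms: none
Why: LiAlH4 reduction of an aromatic methyl ester to the benzylic alcohol is reliable and the chroman ether is inert to hydride.

Step 5
Reactants: 9 (2,2-dimethylchroman-6-yl)methanol
Product: 10 2,2-dimethylchroman-6-carbaldehyde
Conditions: activated MnO2 (10 equiv), CH2Cl2, rt
Reagents that add atoms: none
Why: Activated MnO2 oxidises benzylic alcohols selectively and stops at the aldehyde.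

Step 6
Reactants: 11 5-bromo-2,4-dihydroxyacetophenone; 12 isoprene
Product: 13 1-[(2R)-6-hydroxy-2-(prop-1-en-2-yl)-2,3-dihydro-1-benzofuran-5-yl]ethan-1-one
Conditions: Pd2(dba)3·CHCl3 (5 mol %), chiral tert-butanesulfinamide-based monophosphine (TY-Phos type, 12 mol %, antipode giving 2R), NaOPh (3 equiv), 12 (5 equiv), toluene, 60 °C, sealed tube
Reagents that add atoms: none
Why: In this enantioselective Heck/Tsuji–Trost heteroannulation of an o-bromophenol with a 1,3-diene, the aryl-Pd species adds to the unsubstituted vinyl terminus of isoprene and the resulting π-allyl-Pd is captured 5-exo at its internal carbon by the adjacent C4 phenoxide, the chiral ligand fixing the face of C–O bond formation and hence (R) at C2, while the chelated C2 hydroxyl para to bromine cannot reach the allyl unit.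

Step 7
Reactants: 13 1-[(2R)-6-hydroxy-2-(prop-1-en-2-yl)-2,3-dihydro-1-benzofuran-5-yl]ethan-1-one
Product: 14 1-[(2R)-6-hydroxy-2-(2-hydroxypropan-2-yl)-2,3-dihydro-1-benzofuran-5-yl]ethan-1-one
Conditions: Co(acac)2 (20 mol %), PhSiH3 (3 equiv), O2 (1 atm), THF, rt
Reagents that add atoms: dioxygen, O=O
Why: Mukaiyama hydration (cobalt-hydride hydrogen-atom transfer to the 1,1-disubstituted alkene, O2 capture of the tertiary radical and reduction by the silane) gives the Markovnikov tertiary alcohol under neutral conditions that spare the aryl ketone and the C2–O bond, so the (R) centre, which is not a reacting atom, is retained.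

Step 8
Reactants: 14 1-[(2R)-6-hydroxy-2-(2-hydroxypropan-2-yl)-2,3-dihydro-1-benzofuran-5-yl]ethan-1-one; 10 2,2-dimethylchroman-6-carbaldehyde
Product: 16 (2E)-3-(2,2-dimethylchroman-6-yl)-1-[(2R)-6-hydroxy-2-(2-hydroxypropan-2-yl)-2,3-dihydro-1-benzofuran-5-yl]prop-2-en-1-one, via aldol adduct 15 (not isolated)
Conditions: KOH (50% aq, 10 equiv), EtOH, rt, 48 h; 1 M HCl to pH 5, 0 °C
Reagents that add atoms: none
Why: In this Claisen–Schmidt condensation the enolate of 14 adds to the non-enolisable aldehyde 10 and the aldol 15 loses water by E1cB to the conjugated, thermodynamically favoured (E)-enone, strong base holding the 2'-hydroxychalcone open as its phenoxide rather than as the flavanone, and the C2 stereocentre carrying no acidic hydrogen.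

**Compound list**
1 | methyl pent-4-ynoate | C#CCCC(=O)OC | starting material
2 | 2-methylhex-5-yn-2-ol | C#CCCC(C)(C)O | intermediate
3 | trichloroethylene | ClC=C(Cl)Cl | starting material
4 | 5-{[(E)-1,2-dichloroethenyl]oxy}-5-methylhex-1-yne | C#CCCC(C)(C)O/C(Cl)=C\Cl | intermediate
5 | 1-lithio-5-[(lithioethynyl)oxy]-5-methylhex-1-yne | [Li]C#COC(C)(C)CCC#C[Li] | intermediate
6 | 5-(ethynyloxy)-5-methylhex-1-yne | C#COC(C)(C)CCC#C | intermediate
7 | methyl propiolate | C#CC(=O)OC | starting material
8 | methyl 2,2-dimethylchroman-6-carboxylate | COC(=O)c1ccc2OC(C)(C)CCc2c1 | intermediate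
9 | (2,2-dimethylchroman-6-yl)methanol | OCc1ccc2OC(C)(C)CCc2c1 | intermediate
10 | 2,2-dimethylchroman-6-carbaldehyde | O=Cc1ccc2OC(C)(C)CCc2c1 | intermediate
11 | 5-bromo-2,4-dihydroxyacetophenone | CC(=O)c1cc(Br)c(O)cc1O | starting material
12 | isoprene | C=CC(C)=C | starting material
13 | 1-[(2R)-6-hydroxy-2-(prop-1-en-2-yl)-2,3-dihydro-1-benzofuran-5-yl]ethan-1-one | CC(=O)c1cc2c(cc1O)O[C@@H](C(C)=C)C2 | intermediate
14 | 1-[(2R)-6-hydroxy-2-(2-hydroxypropan-2-yl)-2,3-dihydro-1-benzofuran-5-yl]ethan-1-one | CC(=O)c1cc2c(cc1O)O[C@@H](C(C)(C)O)C2 | intermediate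
15 | 3-(2,2-dimethylchroman-6-yl)-3-hydroxy-1-[(2R)-6-hydroxy-2-(2-hydroxypropan-2-yl)-2,3-dihydro-1-benzofuran-5-yl]propan-1-one (both carbinol epimers) | CC1(C)CCc2cc(C(O)CC(=O)c3cc4c(cc3O)O[C@@H](C(C)(C)O)C4)ccc2O1 | intermediate
16 | (2E)-3-(2,2-dimethylchroman-6-yl)-1-[(2R)-6-hydroxy-2-(2-hydroxypropan-2-yl)-2,3-dihydro-1-benzofuran-5-yl]prop-2-en-1-one | CC1(C)CCc2cc(/C=C/C(=O)c3cc4c(cc3O)O[C@@H](C(C)(C)O)C4)ccc2O1 | target

**Total step count:** 8. **Longest linear sequence:** 6 (steps 1, 2, 3, 4, 5, 8); the ketone branch takes steps 6 and 7.

**Steps most likely to fail**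

Step 3 (carries the label). Several processes could defeat it:
- self-oligomerisation of the electron-rich ethynyl ether terminus;
- 1:2 co-trimerisation of that terminus with the propiolate, which may outrun ring closure over the four-atom tether;
- retro-ene fragmentation or adventitious hydration of the ynol ether;
- incomplete regiocontrol.

The fallback uses known chemistry and no cycloaddition. It sets out from isoprene 12, which is condensed with commercial methyl 4-hydroxybenzoate under acid catalysis (85% H3PO4 or Amberlyst-15, heptane, 60–70 °C). Friedel–Crafts prenylation ortho to the hydroxyl gives methyl 4-hydroxy-3-(3-methylbut-2-en-1-yl)benzoate F1. Under the same acid, F1 undergoes Markovnikov hydroalkoxylation of its trisubstituted alkene to the chroman. The route is rejoined at 8.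

Step 2. Three processes could reduce the supply of 6:
- metalation of the free alkyne by KH and its addition to the chloroalkyne electrophile;
- sluggish addition of the hindered tertiary alkoxide;
- loss of the volatile, heat- and acid-sensitive product on isolation.

The fallback sets out from 2. O-Formylation (acetic formic anhydride, pyridine, 0 °C) gives 2-methylhex-5-yn-2-yl formate F2. Wittig-type dichloromethylenation of the formyl C=O (PPh3, CCl4, THF, 60 °C) gives 5-[(2,2-dichloroethenyl)oxy]-5-methylhex-1-yne F3. The O–C(sp2) bond is thus made by acylation rather than by alkoxide attack on a chloroalkyne, and no strong base meets the free alkyne before the last operation. n-BuLi (3.3 equiv, −78 °C) converts F3 into 5, where the route is rejoined, and the water quench then gives 6.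

Step 6. Three processes could spoil it:
- catalyst inhibition by the doubly deprotonated resorcinol ketone;
- insertion of isoprene at its wrong terminus;
- insufficient facial selectivity in the C–O bond-forming allylic substitution.

The fallback replaces catalyst-controlled annulation by reagent-controlled epoxidation and sets out from 11.
- Selective silylation of the non-chelated 4-OH (TBSCl, imidazole, DMF) gives 1-[5-bromo-4-(tert-butyldimethylsilyloxy)-2-hydroxyphenyl]ethan-1-one F4.
- Stille coupling with tributyl(3-methylbut-2-en-1-yl)stannane (Pd(PPh3)4, DMF, 100 °C) gives 1-[4-(tert-butyldimethylsilyloxy)-2-hydroxy-5-(3-methylbut-2-en-1-yl)phenyl]ethan-1-one F5.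
- Shi epoxidation with the L-fructose-derived ketone (Oxone, K2CO3 buffer, MeCN–dimethoxymethane, 0 °C) gives 1-[4-(tert-butyldimethylsilyloxy)-5-{[(2S)-3,3-dimethyloxiran-2-yl]methyl}-2-hydroxyphenyl]ethan-1-one F6.
- TBAF (THF, 0 °C) frees the phenoxide, which opens the epoxide 5-exo-tet at the secondary carbon with inversion to the (R) centre.

The route is rejoined at 14, so 13 and step 7 are bypassed.

**Further compounds**
F1 | step 3 | methyl 4-hydroxy-3-(3-methylbut-2-en-1-yl)benzoate | COC(=O)c1ccc(O)c(CC=C(C)C)c1
F2 | step 2 | 2-methylhex-5-yn-2-yl formate | C#CCCC(C)(C)OC=O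
F3 | step 2 | 5-[(2,2-dichloroethenyl)oxy]-5-methylhex-1-yne | C#CCCC(C)(C)OC=C(Cl)Cl
F4 | step 6 | 1-[5-bromo-4-(tert-butyldimethylsilyloxy)-2-hydroxyphenyl]ethan-1-one | CC(=O)c1cc(Br)c(O[Si](C)(C)C(C)(C)C)cc1O
F5 | step 6 | 1-[4-(tert-butyldimethylsilyloxy)-2-hydroxy-5-(3-methylbut-2-en-1-yl)phenyl]ethan-1-one | CC(=O)c1cc(CC=C(C)C)c(O[Si](C)(C)C(C)(C)C)cc1O
F6 | step 6 | 1-[4-(tert-butyldimethylsilyloxy)-5-{[(2S)-3,3-dimethyloxiran-2-yl]methyl}-2-hydroxyphenyl]ethan-1-one | CC(=O)c1cc(C[C@@H]2OC2(C)C)c(O[Si](C)(C)C(C)(C)C)cc1O
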